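Compound numbers used throughout (structures in the list after the steps): 1 3-hydroxy-4,5-dimethoxybenzaldehyde; 2 its triisopropylsilyl ether; 3 3,4,5-trimethoxybenzaldehyde; 4 (2-carboxyethyl)triphenylphosphonium bromide; 5 carboxylate ylide; 6 (E)-4-(3,4,5-trimethoxyphenyl)but-3-enoic acid; 7 (S)-4-benzyl-2-oxazolidinone; 8 mixed pivalic anhydride; 9 N-acyl oxazolidinone; 10 boron enolate; 11 syn-aldol adduct; 12 styrenyl 1,3-diol; 13 alkylpalladium chloride; 14 acylpalladium chloride; 15 bicyclic lactone; 16 lactol; 17 oxocarbenium ion; 18 silyl-protected furofuran; 19 target.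

## Analysis of the target

The target 19 is a furofuran lignan, a cis-fused 3,7-dioxabicyclo[3.3.0]octane numbered here C1 (bridgehead), C2, O3, C4, C5 (bridgehead), C6, O7, C8, so that ring A is C1–C2–O3–C4–C5 and ring B is C5–C6–O7–C8–C1. C2 carries a 3-hydroxy-4,5-dimethoxyphenyl group and C6 a 3,4,5-trimethoxyphenyl group; the two halves differ by one O-methyl group, so the core is symmetric in all but the arenes and the two arenes must come from separate building blocks. There are four contiguous stereocentres, (1R,2S,5R,6S): the ring fusion can only be cis, and each aryl group is exo, meaning that the C2 aryl group is trans to C8 across ring A and the C6 aryl group is trans to C4 across ring B. The benzylic ether bonds C2–O3 and C6–O7 lie next to electron-rich arenes; strong acid ionises them and epimerises C2 or C6, and hydrogenolysis cleaves them, so a benzyl group cannot protect the phenol, which is itself oxidisable and must be masked in any oxidative step. The difficulty is to set all four centres in the absolute sense on an almost symmetric core without confusing the two arenes. The strategy rests on C4: it is a lone methylene between O3 and C5 and can therefore enter as a carbonyl carbon by carbonylation. If C5=C6 is drawn as an (E)-styrene, C1 becomes an allylic carbon bearing both the C8 hydroxymethyl arm (O7) and the C2 carbinol (O3); adding O7 to C6 and a carbonyl C4 to C5, with O3 closing onto C4, then builds rings A and B and the centres C5 and C6 in one operation.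

## Retrosynthetic reasoning

19 to 18. The phenolic O–H is traced back to an O–Si bond. The triisopropylsilyl ether in 18 is chosen because it has to pass a boron aldol reaction, two hydride reductions, an acidic oxidative carbonylation and a Lewis-acid reduction, and because its removal at the end touches neither benzylic ether.

18 to 15 by way of 16. The two C4–H bonds are cut, which raises C4 to the carboxyl level in lactone 15. Nothing else changes; the gain is that C4 becomes a carbonyl carbon bonded only to O3 and C5 and can be brought in by carbonylation. Forward, the lactone has to be taken down to the cyclic ether through lactol 16 and oxocarbenium ion 17 without opening ring A at the benzylic C2–O3 bond.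

15 to 12. Three bonds are cut together: C6–O7, C4–C5 and O3–C4. This removes C4 and opens both rings, leaving the acyclic diol 12 with an (E)-styrene at C5=C6 and the two hydroxyl-bearing arms on C1. The cut is made here because every carbon left in 12 belongs to acid 6 (C8, C1, C5, C6) or aldehyde 2 (C2), and because the stereocentres left, C1 and C2, are exactly those of a syn-aldol. The forward reaction has to add O7 and the new carbonyl carbon anti across the alkene, on the face that puts C4 cis to the C2 arm (through 13 and 14), and has to let O7 rather than O3 attack C6.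

12 to 11. C8 is raised from the alcohol to the acyl level and attached to oxazolidinone 7. The gain is that C1 becomes an enolisable α-carbon next to a controlling auxiliary. Forward, the exocyclic carbonyl must be reduced selectively and the auxiliary released.

11 to 9 and 2. The C1–C2 bond is cut as an aldol bond, which separates the two arenes into imide 9 and aldehyde 2. It is the only C–C bond in 12 that joins two stereocentres, and an auxiliary-controlled syn-aldol reaction through boron enolate 10 sets both absolutely. The syn relationship is the one that becomes "C2 aryl trans to C8" in ring A.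

9 to 6 and 7; 6 to 3 and 4; 2 to 1. The N-acyl bond of 9 is cut to acid 6 and auxiliary 7, joined forward through mixed anhydride 8. In 6 the C5=C6 double bond is cut as a Wittig bond between aldehyde 3 and phosphonium salt 4, through ylide 5; the (E) geometry matters because the key step translates it into the configuration of C6. Aldehyde 2 is the silyl ether of phenol 1.

## Alternatives that were turned down

Alternative 1: Only ring A is disconnected, at C1–C2 and O3–C4.
- Key step: aldehyde 2 would be allylated by the 2-(methoxycarbonyl)allylboronate A2, whose γ-carbon already carries the silyloxymethyl arm (C8, O7), under a chiral acid catalyst. The chair transition state forms C1–C2 and the boron-bound O3 then closes onto the ester, giving the trans α-methylene lactone A1 with C1 and C2 set.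
- For: a closed transition state, a trans relationship that follows from the alkene geometry of A2, catalytic asymmetric induction, and an established reaction type, which the key step chosen here is not.
- Against: A1 contains neither the C6 arene nor the C6–O7 bond. Its exocyclic methylene carbon is C6, so arylation at that carbon, desilylation of O7 and closure of ring B by conjugate addition of O7 to an arylidene lactone (5-endo-trig) must follow. C5 and C6 would be set in that last, poorly controlled step, and A2 itself needs several steps with defined geometry.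
- Comparison: on certainty of the key step Alternative 1 is stronger. The chosen strategy offers in exchange both rings and the remaining two stereocentres from one step, and a shorter route.

Alternative 2: The skeleton is cut at C5–C6 and C1–C2 around a butenolide whose ring atoms become C4, C5, C1 and C8; no ring of the target is formed.
- Key step: the 2-lithio derivative of dithiane A4 (the masked acyl anion of aldehyde 3) adds to the β-carbon of the menthyloxybutenolide A5 on the face away from the menthyloxy group, and the lactone enolate is trapped in the same flask by aldehyde 2 to give A3.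
- For: two C–C bonds and three components in one flask, a trans C1/C5 relationship and an absolute configuration that come reliably from a cheap acetal auxiliary, and a long-established reaction type for lignans. On robustness of C–C bond formation it is stronger than the chosen plan, and its length is similar.
- Against: C6 enters at the ketone level and C4 at the acetal level, so sulfur must be removed in the presence of electron-rich arenes and everything reduced to a tetraol. The C2 carbinol forms with little control. Rings A and B close only at the end, under acid, through benzylic cations at C2 and C6, so the exo orientation of both arenes depends on that closure and not on the key step.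
- Comparison: the chosen strategy closes both rings in the key step and needs no redox detour at C6 and no cation chemistry on the aryl carbinols. Alternative 2 is kept as the fallback.

Alternative 3: Ring B is disconnected at C5–C6 and C1–C8 as a (3+2) cycloaddition.
- Key step: a carbonyl ylide, released from the α-silyl chloromethyl ether A7 by a fluoride source and carrying the trimethoxyphenyl group on one terminus, adds across the C1=C5 bond of the enantiopure 5-aryl butenolide A8 (ring A at the lactone level) on the face away from its aryl group, giving A6.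
- For: A6 is the methoxymethyl analogue of lactone 15, so this plan reaches the same kind of intermediate with the same short endgame, and more convergently, with two C–C bonds made in the key step. On these points it is as strong as or stronger than the chosen route.
- Against: three selectivities rest on nothing in the structure. The aryl-bearing terminus of the unsymmetrical, non-stabilised ylide must bond to C5 (α to the carbonyl) and the methylene terminus to C1. The C6 aryl group must end up exo, which depends on ylide geometry and mode of approach. The C2–H of A8 is benzylic, allylic and α to oxygen, so basic fluoride threatens the one stereocentre that relays the absolute configuration. A8 also needs its own asymmetric synthesis.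
- Comparison: in the chosen strategy the regiochemistry is fixed by tethering, the absolute configuration comes from an auxiliary-controlled aldol reaction, and C6 is tied to C5 by the addition mechanism.

Key step: step 6

Assumption: aldehyde 1 is taken as a commercial compound; 13 and 14 are written without their further ligands on palladium, and metal alkoxide forms of products that exist only until aqueous work-up carry no number.

## Route

Step 1
Reactants: 1 3-hydroxy-4,5-dimethoxybenzaldehyde
Product: 2 3,4-dimethoxy-5-(triisopropylsilyloxy)benzaldehyde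
Conditions: i-Pr3SiCl, imidazole, DMF, rt
Reagents that add atoms: triisopropylsilyl chloride, CC(C)[Si](Cl)(C(C)C)C(C)C
Why: Imidazole-promoted silylation of the phenol; the aldehyde is inert, and the bulky aryl silyl ether is chosen to survive boron enolate chemistry, hydrides, the buffered acidic carbonylation and BF3·OEt2.

Step 2
Reactants: 3 3,4,5-trimethoxybenzaldehyde; 4 (2-carboxyethyl)triphenylphosphonium bromide
Product: 6 (E)-4-(3,4,5-trimethoxyphenyl)but-3-enoic acid, via carboxylate ylide 5 (not isolated)
Conditions: 4, NaN(SiMe3)2 (2.1 equiv), THF, −78 → 0 °C; then 3, 0 °C → rt; aq. HCl; recrystallisation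
Reagents that add atoms: none
Why: Wittig reaction of the carboxylate ylide with an aryl aldehyde, a combination that is known to favour (E)-4-arylbut-3-enoic acids; the alkene stays conjugated with the arene, and crystallisation of the acid should remove any (Z)-isomer.

Step 3
Reactants: 6 (E)-4-(3,4,5-trimethoxyphenyl)but-3-enoic acid; 7 (S)-4-benzyl-2-oxazolidinone
Product: 9 (S)-4-benzyl-3-[(E)-4-(3,4,5-trimethoxyphenyl)but-3-enoyl]oxazolidin-2-one, via mixed pivalic anhydride 8 (not isolated)
Conditions: t-BuCOCl, Et3N, THF, −20 °C; then LiCl, 7, −20 °C → rt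
Reagents that add atoms: none
Why: N-Acylation of the oxazolidinone through a mixed anhydride, which is attacked at its less hindered carbonyl; the mild LiCl/Et3N conditions avoid strong base and should leave the β,γ-alkene in place.

Step 4
Reactants: 9 (S)-4-benzyl-3-[(E)-4-(3,4,5-trimethoxyphenyl)but-3-enoyl]oxazolidin-2-one; 2 3,4-dimethoxy-5-(triisopropylsilyloxy)benzaldehyde
Product: 11 (S)-4-benzyl-3-{(2S,3S)-3-[3,4-dimethoxy-5-(triisopropylsilyloxy)phenyl]-3-hydroxy-2-[(E)-2-(3,4,5-trimethoxyphenyl)ethenyl]propanoyl}oxazolidin-2-one, via boron enolate 10 (not isolated)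
Conditions: Bu2BOTf, i-Pr2NEt, CH2Cl2, −78 → 0 °C; then 2, −78 → 0 °C; pH 7 buffer, MeOH, H2O2, 0 °C
Reagents that add atoms: none
Why: Evans syn-aldol reaction: the (Z)-boron enolate reacts at its α-carbon through a chair Zimmerman–Traxler transition state on the face away from the benzyl group of the auxiliary, which sets C1 and C2 as the (2S,3S) syn adduct. This syn relationship is the one that later places the C2 aryl group trans to C8 in ring A.

Step 5
Reactants: 11 (S)-4-benzyl-3-{(2S,3S)-3-[3,4-dimethoxy-5-(triisopropylsilyloxy)phenyl]-3-hydroxy-2-[(E)-2-(3,4,5-trimethoxyphenyl)ethenyl]propanoyl}oxazolidin-2-one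
Product: 12 (1S,2R)-1-[3,4-dimethoxy-5-(triisopropylsilyloxy)phenyl]-2-[(E)-2-(3,4,5-trimethoxyphenyl)ethenyl]propane-1,3-diol
Conditions: LiBH4, MeOH (1 equiv), THF, 0 °C
Reagents that add atoms: none
Why: Reductive cleavage of the N-acyl oxazolidinone by LiBH4 at the more electrophilic exocyclic carbonyl, which turns C8 into the hydroxymethyl group and releases the auxiliary; alkene, silyl ether and both stereocentres are not affected.

Step 6
Reactants: 12 (1S,2R)-1-[3,4-dimethoxy-5-(triisopropylsilyloxy)phenyl]-2-[(E)-2-(3,4,5-trimethoxyphenyl)ethenyl]propane-1,3-diol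
Product: 15 (1R,2S,5S,6S)-2-[3,4-dimethoxy-5-(triisopropylsilyloxy)phenyl]-6-(3,4,5-trimethoxyphenyl)-3,7-dioxabicyclo[3.3.0]octan-4-one, via alkylpalladium chloride 13 (not isolated), via acylpalladium chloride 14 (not isolated)
Conditions: PdCl2 (10 mol %), CuCl2 (3 equiv), NaOAc (3 equiv), CO (1 atm), AcOH, rt
Reagents that add atoms: carbon monoxide, [C-]#[O+]
Why: Proposed new method: PdCl2 should bind the C5=C6 styrene of 12 on the face that carries the C2 carbinol arm, with O3–H as a second ligand, and the primary hydroxyl O7 should attack the benzylic carbon C6 from the opposite face, closing ring B in the 5-endo-trig mode (C6–O7) and giving alkylpalladium chloride 13. CO then inserts into the C5–Pd bond with retention (C4–C5, acylpalladium chloride 14), O3 captures the acyl carbon in a 5-exo-trig closure of ring A (O3–C4), and the zerovalent palladium set free is reoxidised by CuCl2 while NaOAc takes up the HCl. The closest known reaction type is the PdCl2/CuCl2 oxycarbonylative bicyclisation of pent-4-ene-1,3-diols to cis-fused bicyclic lactones, which opens with a 5-exo oxypalladation; the 5-endo opening needed here is not known for this substrate class and is expected to be made possible by the electron-rich arene at C6, which directs the oxygen nucleophile to the benzylic carbon as in the Wacker oxidation of styrenes. C6 is controlled by the anti addition of O7 and palladium across the (E)-alkene, which puts the C6 aryl group trans to C4, and the chloride-rich medium is chosen because it favours anti over syn oxypalladation. C5 is controlled by the face that palladium occupies: only an alkylpalladium with C5–Pd cis to the C2 arm can lactonise, so any bicyclic lactone that forms is cis-fused and, through the anti addition, carries the C6 aryl group exo. The step also needs O7 and not O3 to attack C6; the less hindered primary hydroxyl, the less crowded ring it forms and the binding of O3 to palladium on the far face should secure this. An alkoxycarbonylpalladium species formed at O3 would lead to the same product by alkene insertion and displacement of benzylic palladium by O7 with inversion, whereas buffered AcOH should suppress the corresponding species at O7. C1 and C2 are not touched.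

Step 7
Reactants: 15 (1R,2S,5S,6S)-2-[3,4-dimethoxy-5-(triisopropylsilyloxy)phenyl]-6-(3,4,5-trimethoxyphenyl)-3,7-dioxabicyclo[3.3.0]octan-4-one
Product: 16 (1R,2S,5S,6S)-2-[3,4-dimethoxy-5-(triisopropylsilyloxy)phenyl]-6-(3,4,5-trimethoxyphenyl)-3,7-dioxabicyclo[3.3.0]octan-4-ol (both C4 epimers)
Conditions: i-Bu2AlH (1.2 equiv), CH2Cl2, −78 °C; aq. potassium sodium tartrate (KNaC4H4O6)
Reagents that add atoms: none
Why: Partial reduction of a γ-lactone to the lactol, possible because the tetrahedral aluminium alkoxide is stable at −78 °C; the new hemiacetal centre at C4 is of no consequence because step 8 removes it.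

Step 8
Reactants: 16 (1R,2S,5S,6S)-2-[3,4-dimethoxy-5-(triisopropylsilyloxy)phenyl]-6-(3,4,5-trimethoxyphenyl)-3,7-dioxabicyclo[3.3.0]octan-4-ol
Product: 18 (1R,2S,5R,6S)-2-[3,4-dimethoxy-5-(triisopropylsilyloxy)phenyl]-6-(3,4,5-trimethoxyphenyl)-3,7-dioxabicyclo[3.3.0]octane, via oxocarbenium ion 17 (not isolated)
Conditions: Et3SiH, BF3·OEt2, CH2Cl2, −78 → −40 °C
Reagents that add atoms: none
Why: Ionic hydrogenation of a lactol: BF3·OEt2 ionises the C4 hydroxyl to the cyclic oxocarbenium ion and Et3SiH delivers hydride to C4, which becomes a methylene and carries no stereocentre. The low temperature should keep the benzylic C2–O3 and C6–O7 bonds from ionising.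

Step 9
Reactants: 18 (1R,2S,5R,6S)-2-[3,4-dimethoxy-5-(triisopropylsilyloxy)phenyl]-6-(3,4,5-trimethoxyphenyl)-3,7-dioxabicyclo[3.3.0]octane
Product: 19 5-[(1R,2S,5R,6S)-6-(3,4,5-trimethoxyphenyl)-3,7-dioxabicyclo[3.3.0]octan-2-yl]-2,3-dimethoxyphenol
Conditions: Bu4NF, AcOH, THF, 0 °C
Reagents that add atoms: none
Why: Fluoride cleavage of the aryl silyl ether, driven by Si–F bond formation; acetic acid buffers the phenoxide, and the methyl ethers and benzylic C–O bonds are inert.

## Compound list

1 | 3-hydroxy-4,5-dimethoxybenzaldehyde | COc1cc(C=O)cc(O)c1OC | starting material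
2 | 3,4-dimethoxy-5-(triisopropylsilyloxy)benzaldehyde | COc1cc(C=O)cc(O[Si](C(C)C)(C(C)C)C(C)C)c1OC | intermediate
3 | 3,4,5-trimethoxybenzaldehyde | COc1cc(C=O)cc(OC)c1OC | starting material
4 | (2-carboxyethyl)triphenylphosphonium bromide | OC(=O)CC[P+](c1ccccc1)(c1ccccc1)c1ccccc1.[Br-] | starting material
5 | sodium 3-(triphenylphosphoranylidene)propanoate, the carboxylate ylide (formed in the flask) | [Na+].[O-]C(=O)CC=P(c1ccccc1)(c1ccccc1)c1ccccc1 | intermediate
6 | (E)-4-(3,4,5-trimethoxyphenyl)but-3-enoic acid | OC(=O)C/C=C/c1cc(OC)c(OC)c(OC)c1 | intermediate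
7 | (S)-4-benzyl-2-oxazolidinone | O=C1OC[C@H](Cc2ccccc2)N1 | starting material
8 | (E)-4-(3,4,5-trimethoxyphenyl)but-3-enoic pivalic anhydride (formed in the flask) | CC(C)(C)C(=O)OC(=O)C/C=C/c1cc(OC)c(OC)c(OC)c1 | intermediate
9 | (S)-4-benzyl-3-[(E)-4-(3,4,5-trimethoxyphenyl)but-3-enoyl]oxazolidin-2-one | O=C(C/C=C/c1cc(OC)c(OC)c(OC)c1)N1C(=O)OC[C@@H]1Cc1ccccc1 | intermediate
10 | (S)-4-benzyl-3-[(1Z,3E)-1-(dibutylboryloxy)-4-(3,4,5-trimethoxyphenyl)buta-1,3-dienyl]oxazolidin-2-one, the boron enolate (formed in the flask) | CCCCB(CCCC)O/C(=C\C=C\c1cc(OC)c(OC)c(OC)c1)N1C(=O)OC[C@@H]1Cc1ccccc1 | intermediate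
11 | (S)-4-benzyl-3-{(2S,3S)-3-[3,4-dimethoxy-5-(triisopropylsilyloxy)phenyl]-3-hydroxy-2-[(E)-2-(3,4,5-trimethoxyphenyl)ethenyl]propanoyl}oxazolidin-2-one | O=C([C@@H](/C=C/c1cc(OC)c(OC)c(OC)c1)[C@H](O)c1cc(O[Si](C(C)C)(C(C)C)C(C)C)c(OC)c(OC)c1)N1C(=O)OC[C@@H]1Cc1ccccc1 | intermediate
12 | (1S,2R)-1-[3,4-dimethoxy-5-(triisopropylsilyloxy)phenyl]-2-[(E)-2-(3,4,5-trimethoxyphenyl)ethenyl]propane-1,3-diol | OC[C@@H](/C=C/c1cc(OC)c(OC)c(OC)c1)[C@H](O)c1cc(O[Si](C(C)C)(C(C)C)C(C)C)c(OC)c(OC)c1 | intermediate
13 | alkylpalladium chloride from 5-endo oxypalladation of 12: ring B closed, C5–Pd trans to the C6 aryl group and cis to the C2 carbinol arm (formed in the flask) | O[C@H](c1cc(OC)c(OC)c(O[Si](C(C)C)(C(C)C)C(C)C)c1)[C@H]1CO[C@H](c2cc(OC)c(OC)c(OC)c2)[C@H]1[Pd]Cl | intermediate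
14 | acylpalladium chloride from CO insertion into 13 with retention at C5 (formed in the flask) | O[C@H](c1cc(OC)c(OC)c(O[Si](C(C)C)(C(C)C)C(C)C)c1)[C@H]1CO[C@H](c2cc(OC)c(OC)c(OC)c2)[C@H]1C(=O)[Pd]Cl | intermediate
15 | (1R,2S,5S,6S)-2-[3,4-dimethoxy-5-(triisopropylsilyloxy)phenyl]-6-(3,4,5-trimethoxyphenyl)-3,7-dioxabicyclo[3.3.0]octan-4-one | COc1cc([C@H]2OC(=O)[C@H]3[C@@H]2CO[C@@H]3c4cc(OC)c(OC)c(OC)c4)cc(O[Si](C(C)C)(C(C)C)C(C)C)c1OC | intermediate
16 | (1R,2S,5S,6S)-2-[3,4-dimethoxy-5-(triisopropylsilyloxy)phenyl]-6-(3,4,5-trimethoxyphenyl)-3,7-dioxabicyclo[3.3.0]octan-4-ol (both C4 epimers) | COc1cc([C@H]2OC(O)[C@H]3[C@@H]2CO[C@@H]3c4cc(OC)c(OC)c(OC)c4)cc(O[Si](C(C)C)(C(C)C)C(C)C)c1OC | intermediate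
17 | cyclic O3=C4 oxocarbenium ion derived from 16 (formed in the flask) | COc1cc([C@H]2[O+]=C[C@H]3[C@@H]2CO[C@@H]3c4cc(OC)c(OC)c(OC)c4)cc(O[Si](C(C)C)(C(C)C)C(C)C)c1OC | intermediate
18 | (1R,2S,5R,6S)-2-[3,4-dimethoxy-5-(triisopropylsilyloxy)phenyl]-6-(3,4,5-trimethoxyphenyl)-3,7-dioxabicyclo[3.3.0]octane | COc1cc([C@H]2OC[C@H]3[C@@H]2CO[C@@H]3c4cc(OC)c(OC)c(OC)c4)cc(O[Si](C(C)C)(C(C)C)C(C)C)c1OC | intermediate
19 | 5-[(1R,2S,5R,6S)-6-(3,4,5-trimethoxyphenyl)-3,7-dioxabicyclo[3.3.0]octan-2-yl]-2,3-dimethoxyphenol | COc1cc([C@H]2OC[C@H]3[C@@H]2CO[C@@H]3c2cc(OC)c(OC)c(OC)c2)cc(O)c1OC | target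

## Step count and least certain steps

Total: 9 steps (isolated compounds 2, 6, 9, 11, 12, 15, 16, 18, 19). Longest linear sequence: 8 steps (steps 2 to 9, from 3 and 4 to 19); step 1 is a one-step branch that joins at step 4.

Step 6 (key step, new method).
- What may go wrong: the cascade may not start, because 5-endo attack of oxygen on a palladium-bound styrene is untested in the oxygen series (5-endo heteropalladation of styrenes is known for nitrogen, in the cyclisation of 2-vinylanilines to indoles). β-Hydride elimination from the C5–palladium bond, or capture of C6 by acetate or adventitious water, may then outrun it.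
- It may also start at the wrong oxygen. Both hydroxyls are homoallylic to the alkene; if O3 rather than O7 attacks C6, or if an alkoxycarbonylpalladium species forms at O7, the rings close with both arenes on the same ring. A syn oxypalladation would invert C6.
- Fallback (known chemistry; sets out from aldehydes 2 and 3, returns at 18): the conjugate addition–aldol sequence of Alternative 2. Aldehyde 3 is converted with propane-1,3-dithiol and BF3·OEt2 into dithiane A4. Its 2-lithio derivative (n-BuLi, THF, −78 °C) adds to butenolide A5 anti to the menthyloxy group, and the enolate is trapped with 2 to give lactone A3. PhI(OCOCF3)2 in aqueous MeCN unmasks the C6 ketone, giving the 4-aroyl-5-menthyloxy lactone F1. LiAlH4 (THF, 0 °C) reduces ketone, lactone and menthyl acetal to the 2,3-bis(hydroxymethyl)-1,4-diarylbutane-1,4-diol F2. Catalytic camphorsulfonic acid in CH2Cl2 then closes rings A and B through the benzylic cations at C2 and C6, a closure expected to place each aryl group trans to the neighbouring ring substituent, and gives 18. Because C2 and C6 pass through cations, the carbinol configurations in A3 and F2 do not matter.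

Step 4.
- What may go wrong: amine-mediated migration of the alkene into conjugation with the imide before enolisation, reaction of the dienolate at its γ-carbon, or erosion of the syn selectivity by retro-aldol equilibration with the electron-rich aldehyde.
- Fallback (sets out from 2, returns at 12): C1–C2 is made by allylboration instead of enolate chemistry. Aldehyde 2 reacts with the (E)-4-(tert-butyldimethylsilyloxy)but-2-enylboronic acid pinacol ester F3 under a chiral phosphoric acid ((S)-TRIP, toluene, −30 °C; the enantiomer expected, by analogy with simple aryl aldehydes, to give the (S)-carbinol). The chair transition state should give the anti homoallylic alcohol F4, which has the C1/C2 relationship of 12. Cross-metathesis of its vinyl group with 3,4,5-trimethoxystyrene F5 (from 3 by Wittig methylenation; second-generation Grubbs catalyst, CH2Cl2, 40 °C) installs the (E)-styrene in the primary silyl ether F6. HF·pyridine then removes the alkyl silyl group while the aryl silyl ether stays, giving 12.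

Step 8.
- What may go wrong: ionisation of the benzylic C2–O3 or C6–O7 bonds by BF3·OEt2 in competition with hydride delivery to C4, with epimerisation at C2 or C6 or opening of a ring.
- Fallback (sets out from 15, returns at 18, replaces steps 7 and 8): LiAlH4 (THF, 0 °C) opens the lactone to the ring-B diol F7 (primary alcohol at C4, benzylic alcohol at C2). MsCl (1 equiv) in pyridine at 0 °C sulfonylates the primary hydroxyl to the mesylate F8 (not isolated), and O3 displaces it in a 5-exo-tet closure of ring A. No cation is formed at C2 or C6, and C2 keeps its configuration because its C–O bond is never broken.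

Step 2.
- What may go wrong: incomplete (E)-selectivity, and fragmentation of the β-carboxylate ylide with loss of acrylate before it meets the aldehyde.
- Fallback (sets out from 3, returns at 6): homologation and Knoevenagel–Doebner condensation. Wittig methoxymethylenation of 3 (Ph3P=CHOMe from the phosphonium chloride and KOt-Bu, THF) gives the enol ether F9. Aqueous formic acid hydrolyses it to (3,4,5-trimethoxyphenyl)acetaldehyde F10. Condensation with malonic acid (piperidinium acetate, DMSO, 100 °C) with decarboxylation gives the β,γ-unsaturated acid 6, whose (E) geometry is set under thermodynamic control in conjugation with the arene.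

## Further compounds

F1 | step 6 | trans,trans-3-{(S)-[3,4-dimethoxy-5-(triisopropylsilyloxy)phenyl](hydroxy)methyl}-5-[(1R,2S,5R)-menthyloxy]-4-(3,4,5-trimethoxybenzoyl)dihydrofuran-2(3H)-one | CC(C)[C@@H]1CC[C@@H](C)C[C@H]1O[C@H]2[C@H](C(=O)c3cc(OC)c(OC)c(OC)c3)[C@@H]([C@H](O)c3cc(O[Si](C(C)C)(C(C)C)C(C)C)c(OC)c(OC)c3)C(=O)O2
F2 | step 6 | 1-[3,4-dimethoxy-5-(triisopropylsilyloxy)phenyl]-2,3-bis(hydroxymethyl)-4-(3,4,5-trimethoxyphenyl)butane-1,4-diol (C1 and C5 of the target set; C6 carbinol as a mixture) | OC[C@H]([C@H](O)c1cc(O[Si](C(C)C)(C(C)C)C(C)C)c(OC)c(OC)c1)[C@H](CO)C(O)c1cc(OC)c(OC)c(OC)c1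
F3 | step 4 | (E)-2-[4-(tert-butyldimethylsilyloxy)but-2-enyl]-4,4,5,5-tetramethyl-1,3,2-dioxaborolane | CC1(C)OB(C/C=C/CO[Si](C)(C)C(C)(C)C)OC1(C)C
F4 | step 4 | (1S,2R)-2-[(tert-butyldimethylsilyloxy)methyl]-1-[3,4-dimethoxy-5-(triisopropylsilyloxy)phenyl]but-3-en-1-ol | C=C[C@H](CO[Si](C)(C)C(C)(C)C)[C@H](O)c1cc(O[Si](C(C)C)(C(C)C)C(C)C)c(OC)c(OC)c1
F5 | step 4 | 3,4,5-trimethoxystyrene | C=Cc1cc(OC)c(OC)c(OC)c1
F6 | step 4 | (1S,2R)-2-[(tert-butyldimethylsilyloxy)methyl]-1-[3,4-dimethoxy-5-(triisopropylsilyloxy)phenyl]-4-(3,4,5-trimethoxyphenyl)but-3-en-1-ol, the (E)-alkene | CC(C)(C)[Si](C)(C)OC[C@@H](/C=C/c1cc(OC)c(OC)c(OC)c1)[C@H](O)c1cc(O[Si](C(C)C)(C(C)C)C(C)C)c(OC)c(OC)c1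
F7 | step 8 | {(2S,3R,4R)-4-[(S)-[3,4-dimethoxy-5-(triisopropylsilyloxy)phenyl](hydroxy)methyl]-2-(3,4,5-trimethoxyphenyl)tetrahydrofuran-3-yl}methanol | OC[C@@H]1[C@@H](c2cc(OC)c(OC)c(OC)c2)OC[C@@H]1[C@H](O)c1cc(O[Si](C(C)C)(C(C)C)C(C)C)c(OC)c(OC)c1
F8 | step 8 | primary methanesulfonate of F7 | CS(=O)(=O)OC[C@@H]1[C@@H](c2cc(OC)c(OC)c(OC)c2)OC[C@@H]1[C@H](O)c1cc(O[Si](C(C)C)(C(C)C)C(C)C)c(OC)c(OC)c1
F9 | step 2 | 1,2,3-trimethoxy-5-(2-methoxyethenyl)benzene (E/Z mixture) | COC=Cc1cc(OC)c(OC)c(OC)c1
F10 | step 2 | (3,4,5-trimethoxyphenyl)acetaldehyde | O=CCc1cc(OC)c(OC)c(OC)c1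
A1 | alternative 1 | trans-5-[3,4-dimethoxy-5-(triisopropylsilyloxy)phenyl]-4-[(tert-butyldimethylsilyloxy)methyl]-3-methylenedihydrofuran-2(3H)-one | COc1cc([C@H]2OC(=O)C(=C)[C@@H]2CO[Si](C)(C)C(C)(C)C)cc(O[Si](C(C)C)(C(C)C)C(C)C)c1OC
A2 | alternative 1 | methyl (Z)-4-(tert-butyldimethylsilyloxy)-2-[(4,4,5,5-tetramethyl-1,3,2-dioxaborolan-2-yl)methyl]but-2-enoate | COC(=O)/C(CB1OC(C)(C)C(C)(C)O1)=C\CO[Si](C)(C)C(C)(C)C
A3 | alternative 2 | trans,trans-3-{(S)-[3,4-dimethoxy-5-(triisopropylsilyloxy)phenyl](hydroxy)methyl}-5-[(1R,2S,5R)-menthyloxy]-4-[2-(3,4,5-trimethoxyphenyl)-1,3-dithian-2-yl]dihydrofuran-2(3H)-one | CC(C)[C@@H]1CC[C@@H](C)C[C@H]1O[C@H]2[C@H](C3(c4cc(OC)c(OC)c(OC)c4)SCCCS3)[C@@H]([C@H](O)c3cc(O[Si](C(C)C)(C(C)C)C(C)C)c(OC)c(OC)c3)C(=O)O2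
A4 | alternative 2 | 2-(3,4,5-trimethoxyphenyl)-1,3-dithiane | COc1cc(C2SCCCS2)cc(OC)c1OC
A5 | alternative 2 | (5R)-5-[(1R,2S,5R)-menthyloxy]furan-2(5H)-one | CC(C)[C@@H]1CC[C@@H](C)C[C@H]1O[C@@H]1OC(=O)C=C1
A6 | alternative 3 | 2-[3,4-dimethoxy-5-(methoxymethoxy)phenyl]-6-(3,4,5-trimethoxyphenyl)-3,7-dioxabicyclo[3.3.0]octan-4-one, both aryl groups exo (methoxymethyl analogue of 15) | COc1cc([C@H]2OC[C@H]3[C@@H]2C(=O)O[C@@H]3c4cc(OCOC)c(OC)c(OC)c4)cc(OC)c1OC
A7 | alternative 3 | chloromethyl (3,4,5-trimethoxyphenyl)(trimethylsilyl)methyl ether (racemic) | COc1cc(C(OCCl)[Si](C)(C)C)cc(OC)c1OC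
A8 | alternative 3 | (S)-5-[3,4-dimethoxy-5-(methoxymethoxy)phenyl]furan-2(5H)-one | O=C1C=C[C@@H](c2cc(OCOC)c(OC)c(OC)c2)O1
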